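**Retrosynthetic overview**
1. The C40 target is cut at the central C15–C15' sp2–sp2 single bond (Suzuki–Miyaura) into ring A dienyl iodide 18 and (3'S)-ring B alkenylboronate 20. Both come from one C19 keto aldehyde 17 (Takai iodo- and boryl-olefination), and the C3' carbinol comes from CBS reduction of the same ring ketone.
2. Aldehyde 17 goes back to the C11 retro keto aldehyde 11 by C3 (Wittig) and C5 (Horner–Wadsworth–Emmons) chain extension.
3. Aldehyde 11 comes from ring product 9, which is made by closing C1–C6 in the acyclic allenyl dienone 7 (biomimetic cation–π cyclisation); 7 comes from propargylic alcohol 3 and enol ether 5 (Saucy–Marbet Claisen).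
4. Enabling feature: ring A is a 3,5,5-trimethylcyclohex-2-enone whose gem-dimethyl carbon C1 is β to the C3 carbonyl (a hidden mesityl oxide unit C1=C2–C3=O) and whose C6 carries the exocyclic C6=C7 bond beside C4=C5. The C4=C5–C6=C7 diene is what an allene C5=C6=C7 leaves once its central carbon C6 has bonded to C1 and C4 has lost a proton.
5. Ring order: the carbocycle is closed once (step 4) and serves both ends; ring B is the same ring after enantioselective reduction at C3'; no other ring is formed.

Key step: step 4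

Remark on the chemistry: the exocyclic C6=C7 and C6'=C7' bonds of such retro-polyenes are assumed to be stereochemically mobile under iodine or heat. Compounds 9 to 20 are named and drawn as 6E isomers but are carried as 6E/6Z mixtures, and this geometry is settled once, in step 14.
Assumption: phosphonate 14 is bought; if not, it is one Arbuzov step from ethyl (E)-4-bromo-2-methylbut-2-enoate and P(OEt)3.

**Route**

Step 1
Reactants: 1 (tert-butyldimethylsilyloxy)acetaldehyde; 2 1-propynylmagnesium bromide (MeC≡CMgBr)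
Product: 3 rac-1-[(tert-butyldimethylsilyl)oxy]pent-3-yn-2-ol
Conditions: THF, −78 → 0 °C; then H2O
Reagents that add atoms: none
Why: Grignard addition of the alkynyl nucleophile to the unhindered aldehyde; the carbinol centre is left racemic because it is erased in steps 3 and 4 (allene axis, then sp2 carbon).

Step 2
Reactants: 4 methyl 3-methylbut-2-enoate
Product: 5 2-methoxy-4-methylpenta-1,3-diene
Conditions: Cp2TiMe2 (2 equiv), toluene/THF, 65 °C, dark; filtration through basic Al2O3, used as a toluene solution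
Reagents that add atoms: dimethyltitanocene Cp2TiMe2, [CH3-].[CH3-].[Ti+4].c1cc[cH-]c1.c1cc[cH-]c1
Why: Petasis methylenation, in which Cp2Ti=CH2 formed by α-elimination should convert the conjugated ester carbonyl into the 2-alkoxydiene; no stereocentre is involved.

Step 3
Reactants: 3 rac-1-[(tert-butyldimethylsilyl)oxy]pent-3-yn-2-ol; 5 2-methoxy-4-methylpenta-1,3-diene
Product: 7 rac-9-[(tert-butyldimethylsilyl)oxy]-2,6-dimethylnona-2,6,7-trien-4-one, via propargyl dienyl ether 6 (not isolated)
Conditions: 5 (3 equiv), 2,4-dinitrophenol (5 mol %), toluene, 95 °C, sealed tube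
Reagents that add atoms: none
Why: Saucy–Marbet reaction, in which acid-catalysed alkoxy exchange should give ether 6, whose propargyl Claisen [3,3] shift delivers the terminal CH2 to the methyl-bearing alkyne carbon and releases the β-allenyl ketone; only the racemic, later erased allene axis is formed.

Step 4
Reactants: 7 rac-9-[(tert-butyldimethylsilyl)oxy]-2,6-dimethylnona-2,6,7-trien-4-one
Product: 9 (4E)-4-{2-[(tert-butyldimethylsilyl)oxy]ethylidene}-3,5,5-trimethylcyclohex-2-en-1-one, via aluminium trienolate 8 (not isolated)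
Conditions: Me2AlCl (1.5 equiv), CH2Cl2, −78 → −20 °C; then aq KNaC4H4O6 (potassium sodium tartrate)
Reagents that add atoms: none
Why: Proposed new method: Me2AlCl binds the C3 carbonyl and turns the β,β-dimethyl enone terminus into a tertiary C1 carbocation equivalent; the C5=C6 π bond of the allene attacks it through the central carbon C6 (C1–C6 bond), the resulting C5 cation (allylic once it rotates into conjugation with C6=C7) loses the C4 proton to an aluminium-bound methyl (methane), and the aluminium trienolate 8 is protonated at C2 on work-up, so the net change is a formal intramolecular ene reaction that should deliver the 4-en-3-one, the quaternary gem-dimethyl carbon and the exocyclic C6=C7 bond at once. The closest known reaction types are the Me2AlCl-promoted ene and cation–olefin cyclisations of enones and the acid cyclisation of pseudoionone to the ionones; the new element is an allene as the π-nucleophile, and the sequence copies the cyclase closure of the ψ end (C1 cation, attack of C5=C6 through C6, ε-type loss of H-4). The ring closes in a 6-endo-trig mode at the enone, with both carbons of the reacting C5=C6 bond ending up in the ring. No stereocentre is formed; only the C6=C7 geometry is created, attack anti to the CH2OTBS arm is expected to favour 6Z, and this is left to the later stereomutation. The step needs bonding at C6 rather than C5 or C7 and proton loss from C4 rather than from the C5 methyl; the first is secured because only central-carbon attack gives a tertiary, then allylic, cation in a six-membered ring, the second by conjugation of the new C4=C5 bond with the enolate and with C6=C7, and Me2AlCl as proton scavenger suppresses acid isomerisation of the allene.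

Step 5
Reactants: 9 (4E)-4-{2-[(tert-butyldimethylsilyl)oxy]ethylidene}-3,5,5-trimethylcyclohex-2-en-1-one
Product: 10 (4E)-4-(2-hydroxyethylidene)-3,5,5-trimethylcyclohex-2-en-1-one
Conditions: HF·pyridine, pyridine, THF, 0 °C
Reagents that add atoms: none
Why: Fluoride-mediated desilylation of the primary silyl ether under buffered conditions that should leave the dienone untouched.

Step 6
Reactants: 10 (4E)-4-(2-hydroxyethylidene)-3,5,5-trimethylcyclohex-2-en-1-one
Product: 11 (2E)-2-(2,6,6-trimethyl-4-oxocyclohex-2-en-1-ylidene)acetaldehyde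
Conditions: MnO2 (20 equiv), CH2Cl2, 20 °C
Reagents that add atoms: none
Why: MnO2 oxidation of a primary allylic alcohol to the conjugated aldehyde without over-oxidation.

Step 7
Reactants: 11 (2E)-2-(2,6,6-trimethyl-4-oxocyclohex-2-en-1-ylidene)acetaldehyde; 12 2-(triphenylphosphoranylidene)propanal
Product: 13 (2E,4E)-2-methyl-4-(2,6,6-trimethyl-4-oxocyclohex-2-en-1-ylidene)but-2-enal
Conditions: toluene, 85 °C
Reagents that add atoms: none
Why: Wittig olefination with a stabilised ylide, which should react only at the aldehyde (the hindered conjugated ring ketone is inert) and give the E-trisubstituted C8=C9 bond.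

Step 8
Reactants: 13 (2E,4E)-2-methyl-4-(2,6,6-trimethyl-4-oxocyclohex-2-en-1-ylidene)but-2-enal; 14 ethyl (2E)-4-(diethoxyphosphoryl)-2-methylbut-2-enoate
Product: 15 ethyl (2E,4E,6E,8E)-2,6-dimethyl-8-(2,6,6-trimethyl-4-oxocyclohex-2-en-1-ylidene)octa-2,4,6-trienoate
Conditions: LiN(SiMe3)2 (1.0 equiv, anion pre-formed), THF, −78 → 0 °C
Reagents that add atoms: none
Why: Horner–Wadsworth–Emmons olefination with the lithiated allylic phosphonate, which should be E-selective at the new C10=C11 bond and selective for the aldehyde over the ring ketone.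

Step 9
Reactants: 15 ethyl (2E,4E,6E,8E)-2,6-dimethyl-8-(2,6,6-trimethyl-4-oxocyclohex-2-en-1-ylidene)octa-2,4,6-trienoate
Product: 16 (2E,4E,6E,8E)-8-(4-hydroxy-2,6,6-trimethylcyclohex-2-en-1-ylidene)-2,6-dimethylocta-2,4,6-trien-1-ol (racemic at the ring carbinol)
Conditions: iBu2AlH (5 equiv), CH2Cl2, −78 °C; then aq KNaC4H4O6
Reagents that add atoms: none
Why: Hydride reduction with iBu2AlH takes the ester to the primary allylic alcohol and the enone to the ring carbinol by 1,2-addition; both are allylic and are re-oxidised together in step 10, so no selectivity is required.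

Step 10
Reactants: 16 (2E,4E,6E,8E)-8-(4-hydroxy-2,6,6-trimethylcyclohex-2-en-1-ylidene)-2,6-dimethylocta-2,4,6-trien-1-ol
Product: 17 (2E,4E,6E,8E)-2,6-dimethyl-8-(2,6,6-trimethyl-4-oxocyclohex-2-en-1-ylidene)octa-2,4,6-trienal
Conditions: MnO2 (30 equiv), CH2Cl2, 20 °C, dark
Reagents that add atoms: none
Why: MnO2 oxidation of both allylic alcohols should restore the ring ketone and give the polyenal under neutral conditions that spare the acid-labile ring carbinol until it is oxidised.

Step 11
Reactants: 17 (2E,4E,6E,8E)-2,6-dimethyl-8-(2,6,6-trimethyl-4-oxocyclohex-2-en-1-ylidene)octa-2,4,6-trienal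
Product: 18 (4E)-4-[(2E,4E,6E,8E)-9-iodo-3,7-dimethylnona-2,4,6,8-tetraen-1-ylidene]-3,5,5-trimethylcyclohex-2-en-1-one
Conditions: CrCl2 (8 equiv), CHI3 (2.5 equiv), THF, 0 → 20 °C, dark
Reagents that add atoms: iodoform, IC(I)I
Why: Takai iodo-olefination, in which the gem-dichromium species from CHI3 and divalent chromium should add only to the aldehyde and eliminate to the E-alkenyl iodide.

Step 12
Reactants: 17 (2E,4E,6E,8E)-2,6-dimethyl-8-(2,6,6-trimethyl-4-oxocyclohex-2-en-1-ylidene)octa-2,4,6-trienal
Product: 19 (4E)-3,5,5-trimethyl-4-[(2E,4E,6E,8E)-3,7-dimethyl-9-(4,4,5,5-tetramethyl-1,3,2-dioxaborolan-2-yl)nona-2,4,6,8-tetraen-1-ylidene]cyclohex-2-en-1-one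
Conditions: CrCl2 (8 equiv), LiI (4 equiv), Cl2CHBpin (2 equiv), THF, 20 °C, dark
Reagents that add atoms: 2-(dichloromethyl)-4,4,5,5-tetramethyl-1,3,2-dioxaborolane, ClC(Cl)B1OC(C)(C)C(C)(C)O1
Why: Takai–Utimoto boryl-olefination, the boron counterpart of step 11, which should be aldehyde-selective and E-selective.

Step 13
Reactants: 19 (4E)-3,5,5-trimethyl-4-[(2E,4E,6E,8E)-3,7-dimethyl-9-(4,4,5,5-tetramethyl-1,3,2-dioxaborolan-2-yl)nona-2,4,6,8-tetraen-1-ylidene]cyclohex-2-en-1-one
Product: 20 (1S,4E)-3,5,5-trimethyl-4-[(2E,4E,6E,8E)-3,7-dimethyl-9-(4,4,5,5-tetramethyl-1,3,2-dioxaborolan-2-yl)nona-2,4,6,8-tetraen-1-ylidene]cyclohex-2-en-1-ol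
Conditions: (R)-1-methyl-3,3-diphenyltetrahydro-1H,3H-pyrrolo[1,2-c][1,3,2]oxazaborole ((R)-Me-CBS, 0.3 equiv), catecholborane (2 equiv), toluene, −78 → −40 °C; then MeOH, aq NaHCO3
Reagents that add atoms: none
Why: Corey–Bakshi–Shibata reduction, in which the oxazaborolidine binds the carbonyl with the alkenyl (C4') flank as the large group and delivers hydride to one face; with the (R)-catalyst the usual model for cyclohexenones predicts the (3'S) carbinol.

Step 14
Reactants: 18 (4E)-4-[(2E,4E,6E,8E)-9-iodo-3,7-dimethylnona-2,4,6,8-tetraen-1-ylidene]-3,5,5-trimethylcyclohex-2-en-1-one; 20 (1S,4E)-3,5,5-trimethyl-4-[(2E,4E,6E,8E)-3,7-dimethyl-9-(4,4,5,5-tetramethyl-1,3,2-dioxaborolan-2-yl)nona-2,4,6,8-tetraen-1-ylidene]cyclohex-2-en-1-ol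
Product: 21 (3'S,6E,6'E)-3'-hydroxy-4',5'-didehydro-4,5'-retro-β,β-caroten-3-one (the target)
Conditions: Pd(PPh3)4 (5 mol %), aq K3PO4, THF, 40 °C, degassed, dark; then I2 (1 mol %), CH2Cl2/hexane, 20 °C, diffuse light; crystallisation
Reagents that add atoms: none
Why: Suzuki–Miyaura coupling (oxidative addition of the dienyl iodide to zerovalent palladium, transmetallation of the alkenylboronate, reductive elimination) should form the central C15–C15' bond with retention at both alkenes and tolerate the free ketone and hydroxyl, and the iodine-catalysed stereomutation should funnel 6Z/6'Z material to the (6E,6'E) isomer, which is isolated by crystallisation.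

**Compound list**
1 | (tert-butyldimethylsilyloxy)acetaldehyde | O=CCO[Si](C)(C)C(C)(C)C | starting material
2 | 1-propynylmagnesium bromide | CC#C[Mg]Br | starting material
3 | rac-1-[(tert-butyldimethylsilyl)oxy]pent-3-yn-2-ol | CC#CC(O)CO[Si](C)(C)C(C)(C)C | intermediate
4 | methyl 3-methylbut-2-enoate | COC(=O)C=C(C)C | starting material
5 | 2-methoxy-4-methylpenta-1,3-diene | COC(=C)C=C(C)C | intermediate
6 | rac-tert-butyl(dimethyl)({2-[(4-methylpenta-1,3-dien-2-yl)oxy]pent-3-yn-1-yl}oxy)silane, propargyl dienyl ether (not isolated) | CC#CC(CO[Si](C)(C)C(C)(C)C)OC(=C)C=C(C)C | intermediate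
7 | rac-9-[(tert-butyldimethylsilyl)oxy]-2,6-dimethylnona-2,6,7-trien-4-one (allenyl dienone) | CC(C)=CC(=O)CC(C)=C=CCO[Si](C)(C)C(C)(C)C | intermediate
8 | chloro(methyl)aluminium 4-{2-[(tert-butyldimethylsilyl)oxy]ethylidene}-3,3,5-trimethylcyclohexa-1,5-dien-1-olate (not isolated) | C[Al](Cl)OC1=CC(C)(C)C(=CCO[Si](C)(C)C(C)(C)C)C(C)=C1 | intermediate
9 | (4E)-4-{2-[(tert-butyldimethylsilyl)oxy]ethylidene}-3,5,5-trimethylcyclohex-2-en-1-one | CC1=CC(=O)CC(C)(C)\C1=C/CO[Si](C)(C)C(C)(C)C | intermediate
10 | (4E)-4-(2-hydroxyethylidene)-3,5,5-trimethylcyclohex-2-en-1-one | CC1=CC(=O)CC(C)(C)\C1=C/CO | intermediate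
11 | (2E)-2-(2,6,6-trimethyl-4-oxocyclohex-2-en-1-ylidene)acetaldehyde | CC1=CC(=O)CC(C)(C)\C1=C/C=O | intermediate
12 | 2-(triphenylphosphoranylidene)propanal | CC(C=O)=P(c1ccccc1)(c1ccccc1)c1ccccc1 | starting material
13 | (2E,4E)-2-methyl-4-(2,6,6-trimethyl-4-oxocyclohex-2-en-1-ylidene)but-2-enal | CC1=CC(=O)CC(C)(C)\C1=C/C=C(C)/C=O | intermediate
14 | ethyl (2E)-4-(diethoxyphosphoryl)-2-methylbut-2-enoate | CCOC(=O)/C(C)=C/CP(=O)(OCC)OCC | starting material
15 | ethyl (2E,4E,6E,8E)-2,6-dimethyl-8-(2,6,6-trimethyl-4-oxocyclohex-2-en-1-ylidene)octa-2,4,6-trienoate | CC1=CC(=O)CC(C)(C)\C1=C/C=C(C)/C=C/C=C(C)/C(=O)OCC | intermediate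
16 | (2E,4E,6E,8E)-8-(4-hydroxy-2,6,6-trimethylcyclohex-2-en-1-ylidene)-2,6-dimethylocta-2,4,6-trien-1-ol (racemic carbinol) | CC1=CC(O)CC(C)(C)\C1=C/C=C(C)/C=C/C=C(C)/CO | intermediate
17 | (2E,4E,6E,8E)-2,6-dimethyl-8-(2,6,6-trimethyl-4-oxocyclohex-2-en-1-ylidene)octa-2,4,6-trienal | CC1=CC(=O)CC(C)(C)\C1=C/C=C(C)/C=C/C=C(C)/C=O | intermediate
18 | (4E)-4-[(2E,4E,6E,8E)-9-iodo-3,7-dimethylnona-2,4,6,8-tetraen-1-ylidene]-3,5,5-trimethylcyclohex-2-en-1-one | CC1=CC(=O)CC(C)(C)\C1=C/C=C(C)/C=C/C=C(C)/C=C/I | intermediate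
19 | (4E)-3,5,5-trimethyl-4-[(2E,4E,6E,8E)-3,7-dimethyl-9-(4,4,5,5-tetramethyl-1,3,2-dioxaborolan-2-yl)nona-2,4,6,8-tetraen-1-ylidene]cyclohex-2-en-1-one | CC1=CC(=O)CC(C)(C)\C1=C/C=C(C)/C=C/C=C(C)/C=C/B1OC(C)(C)C(C)(C)O1 | intermediate
20 | (1S,4E)-3,5,5-trimethyl-4-[(2E,4E,6E,8E)-3,7-dimethyl-9-(4,4,5,5-tetramethyl-1,3,2-dioxaborolan-2-yl)nona-2,4,6,8-tetraen-1-ylidene]cyclohex-2-en-1-ol | CC1(C)OB(OC1(C)C)/C=C/C(C)=C/C=C/C(C)=C/C=C2/C(C)=C[C@@H](O)CC2(C)C | intermediate
21 | (3'S,6E,6'E)-3'-hydroxy-4',5'-didehydro-4,5'-retro-β,β-caroten-3-one | CC1=CC(=O)CC(C)(C)\C1=C/C=C(C)/C=C/C=C(C)/C=C/C=C/C(C)=C/C=C/C(C)=C/C=C1/C(C)=C[C@@H](O)CC1(C)C | target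

**Count**
Total steps: 14. Longest linear sequence: 12 steps (1, 3 to 10, 12 to 14).

**Steps most likely to fail**

Step 4. The Lewis acid may instead cause prototropic isomerisation of the allene into the conjugated trienone (followed by Nazarov-type closure), methyl transfer from aluminium to C1, or proton loss from the C5 methyl instead of C4.
Fallback (known chemistry, pericyclic instead of cationic): it sets out from 7. Soft enolisation with Me3SiOTf and Et3N in CH2Cl2 at 0 °C gives the (4E)-trimethylsilyl trienol ether F1; the 4Z isomer is returned to 7 by mild hydrolysis and resubmitted. Heating F1 in toluene at 80 °C brings about the thermal disrotatory 6π-electrocyclisation known for dienyl-allenes and forms the same C1–C6 bond, giving the cyclic silyl dienol ether F2. Aqueous citric acid cleaves only the enol silyl ether, and the route is rejoined at 9.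

Step 3. Acid-mediated equilibration of the enol ether into its 2-alkoxy-2,4-diene isomer (Claisen shift through the wrong carbon), 1,4-addition of the alcohol to the protonated diene, and thermal or acid isomerisation of the product allene may erode the yield of 7.
Fallback (regiochemically unambiguous): it sets out from 3. Johnson orthoester Claisen rearrangement with MeC(OEt)3 and catalytic propionic acid at 140 °C gives ethyl 6-[(tert-butyldimethylsilyl)oxy]-3-methylhexa-3,4-dienoate F3. iBu2AlH at −78 °C reduces it to 6-[(tert-butyldimethylsilyl)oxy]-3-methylhexa-3,4-dienal F4. Addition of Me2C=CHMgBr at −78 °C gives 9-[(tert-butyldimethylsilyl)oxy]-2,6-dimethylnona-2,6,7-trien-4-ol F5, and MnO2 oxidation of this allylic alcohol rejoins the route at 7.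

Step 13. Facial discrimination may be insufficient because the saturated flank (CH2 next to the quaternary carbon) is nearly as bulky as the alkenyl flank, and hydroboration of the polyene may compete.
Fallback (resolution instead of asymmetric reduction): it sets out from 19. Luche reduction (NaBH4, CeCl3·7H2O, MeOH/THF, −40 °C) gives the racemic alcohol F6. Esterification with (S)-2-methoxy-2-phenylacetic acid (N,N'-dicyclohexylcarbodiimide, 4-(dimethylamino)pyridine) and chromatographic separation of the diastereomers gives the (S)-2-methoxy-2-phenylacetate of the (1S)-alcohol F7. Methanolysis with K2CO3 in MeOH rejoins the route at 20.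

Further compounds
F1 | step 4 | (4E)-9-[(tert-butyldimethylsilyl)oxy]-2,6-dimethyl-4-[(trimethylsilyl)oxy]nona-2,4,6,7-tetraene | CC(C)=C/C(O[Si](C)(C)C)=C\C(C)=C=CCO[Si](C)(C)C(C)(C)C
F2 | step 4 | {[(4Z)-4-{2-[(tert-butyldimethylsilyl)oxy]ethylidene}-3,3,5-trimethylcyclohexa-1,5-dien-1-yl]oxy}trimethylsilane | CC1=CC(O[Si](C)(C)C)=CC(C)(C)\C1=C/CO[Si](C)(C)C(C)(C)C
F3 | step 3 | ethyl 6-[(tert-butyldimethylsilyl)oxy]-3-methylhexa-3,4-dienoate (racemic) | CCOC(=O)CC(C)=C=CCO[Si](C)(C)C(C)(C)C
F4 | step 3 | 6-[(tert-butyldimethylsilyl)oxy]-3-methylhexa-3,4-dienal (racemic) | O=CCC(C)=C=CCO[Si](C)(C)C(C)(C)C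
F5 | step 3 | 9-[(tert-butyldimethylsilyl)oxy]-2,6-dimethylnona-2,6,7-trien-4-ol (diastereomer mixture) | CC(C)=CC(O)CC(C)=C=CCO[Si](C)(C)C(C)(C)C
F6 | step 13 | rac-(4E)-3,5,5-trimethyl-4-[(2E,4E,6E,8E)-3,7-dimethyl-9-(4,4,5,5-tetramethyl-1,3,2-dioxaborolan-2-yl)nona-2,4,6,8-tetraen-1-ylidene]cyclohex-2-en-1-ol | CC1(C)OB(OC1(C)C)/C=C/C(C)=C/C=C/C(C)=C/C=C2/C(C)=CC(O)CC2(C)C
F7 | step 13 | (1S,4E)-3,5,5-trimethyl-4-[(2E,4E,6E,8E)-3,7-dimethyl-9-(4,4,5,5-tetramethyl-1,3,2-dioxaborolan-2-yl)nona-2,4,6,8-tetraen-1-ylidene]cyclohex-2-en-1-yl (2S)-2-methoxy-2-phenylacetate | CC1(C)OB(OC1(C)C)/C=C/C(C)=C/C=C/C(C)=C/C=C2/C(C)=C[C@@H](OC(=O)[C@@H](OC)c3ccccc3)CC2(C)C
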